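Subtract the product from what the solid substrate has lost in the east run: at 12.0 min the gap is 0.880 mM, and it has about that size from 2.50 min on. This reckoning reads the gap as starting material in a saturated solution, kept at that level while solid remains.

| setting | east | flask |
|---|---|---|
| solid substrate | 40 mM | 20 mM |
| acid | 0.060 mM | 0.0600 mM |
| remark | run made earlier |  |
| time |  | 40 min |
- east (time / min: solid substrate / %, product / %): 0.833: 99.5, 0; 2.50: 96.8, 0.9; 4.00: 98.3, 0.5; 6.00: 97.0, 1.3; 10.0: 95.2, 2.1; 12.0: 95.1, 2.7

(readings scatter by 0.5 percentage points)
- part of the solid substrate that has reacted (what has only dissolved counts as not reacted) at 40 min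
- pH of the solution at 40 min
- acid is the free proton; pH is minus the decimal logarithm of its molar concentration
- amounts and yields of weak acid count idle adduct too
- given per volume of solution although it is solid: solid substrate
- the numbers in the tables scatter with a standard deviation of 0.5 percentage points
- reactions considered so far: starting material -> weak acid + product; weak acid <-> conjugate base + acid; starting material + acid -> weak acid + acid + product; starting material + weak acid <-> idle adduct; solid substrate <-> starting material
- at the start none of the solid substrate is in solution
- what has only dissolved of solid substrate counts as not reacted

Between 6.00 min and 12.0 min, product rises by 1.4 percentage points, which on 40 mM is 0.0933 mM min⁻¹. Over 40 min, that makes 3.73 mM in the flask, less than its 20 mM of solid substrate, so the first estimate is 18.7% reacted.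

That slope is the weak link, a difference of two readings that each scatter by 0.5 points. Reforged from the reading at 12.0 min, with the clock started at 2.50 min, F = 0.114 mM min⁻¹, the product a saturated solution makes per minute, taken as zero-order in the solid. The flask then reaches 21.3%. The readings do not show how strong the weak acid is, so this reckoning takes the pH of the charged 0.0600 mM of acid.

The forecast gives 19% and pH 3.6; it too carries the rate over unchanged, but reads it as “about 0.09 mM/min” and assumes a pKa of about 4.8.

The flask gives 23.1% and pH 4.22.

    starting material → weak acid + product (k = 7.70 × 10⁻⁴ s⁻¹)
    weak acid ⇌ conjugate base + acid, settled at all times (K = 1.30 × 10⁻¹⁰ M)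
    starting material + acid → weak acid + acid + product (k = 30.0 M⁻¹ s⁻¹)
    starting material + weak acid ⇌ idle adduct, settled at all times (K = 99.0 M⁻¹)
    solid substrate ⇌ starting material, rate k5*(cs5 - [starting material]) while solid is left; crystals form when [starting material] > cs5 (solubility = 1.10 mM, k = 0.00560 s⁻¹)

In the flask, starting material stood at 3.20% at 4.00 min and 3.69% at 40.0 min, while solid substrate fell from 95.4% to 73.2%. Both steps to product ran from that dissolved starting material, with acid at 100% of its charge. Read back over the same clock, the product in the flask, 21.6% at 40.0 min, gives F = 0.115 mM min⁻¹, close to 0.114 mM min⁻¹, and idle adduct at 1.47% makes up the rest of the 23.1%. At that F, the neighbour flask with 12 mM of solid substrate comes to 35.9% product, and it stands at 36.0%.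

The numbers in the tables are calculated on assumed constants; scatter was added.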